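**Retrosynthetic overview**

1. Numbering used below: C1 carries the exocyclic CH2; C2=C3 is the E-alkene; C5 carries CH3; C7 carries OAc; C8=C9 is the tetrasubstituted alkene (CH3 on C9); C10 and C11 are the cyclopentane CH's (C11 bonded to C1); C12, C13 are its CH2's; C14 is the quaternary C–CH3; C15 (next to C14) and C16 (next to C8) are the carbinols.
2. Endgame: desilylation and acetylation ⇐ 11-membered ring closed last at C7–C8 (Nozaki–Hiyama–Kishi, C8 enol triflate + C7 aldehyde) ⇐ C1–C2 by site-selective Suzuki coupling of a C1 enol triflate (from an acetyl group on C11) with an E-alkenylboronate made from 3-methylglutaric anhydride (C5).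
3. Core: C8 and C11 are carried as ketones; one amine-catalysed cascade on an acyclic, racemic keto-enedione aldehyde forms first the cyclopentane (Michael, C10–C14) and then the cyclohexane (aldol, C15–C16); the enedione is unmasked from a 2,3,5-trisubstituted furan.
4. Enabling feature: in the cyclohexene ring the diol carbons C16 and C15 are α and β to C8, an sp2 carbon that can be a ketone, so C15–C16 is a latent aldol bond; C10 is β to that ketone and α to C11 (the carbon that later receives C1), so the ring-fusion bond is a latent Michael bond. C9, C10, C15 and C16 are therefore all correctable (enolisable or retro-aldol-labile), and only quaternary C14 must be set by the catalyst.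
5. Ring order: cyclopentane, then cyclohexane (same operation), then the macrocycle.

Key step: step 7

Assumption (step 7): the pseudo-enantiomer of the cinchona-derived primary amine is chosen so that the (S)-configured quaternary C14 is formed.
Assumption (step 13): (DHQD)2AQN is taken to give the (S)-hemiester; if not, (DHQ)2AQN is used.

**Route**

Step 1
Reactants: 1 methyl 3-methylfuran-2-carboxylate
Product: 2 (3-methylfuran-2-yl)methanol
Conditions: LiAlH4, THF, 0 °C
Reagents that add atoms: none
Why: LiAlH4 reduction of the heteroaryl ester (standard ester-to-alcohol reduction) gives the furfuryl alcohol whose oxygen becomes the C16 oxygen.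

Step 2
Reactants: 2 (3-methylfuran-2-yl)methanol
Product: 3 tert-butyldimethyl[(3-methylfuran-2-yl)methoxy]silane
Conditions: TBSCl, imidazole, DMF, rt
Reagents that add atoms: tert-butyldimethylsilyl chloride, CC(C)(C)[Si](C)(C)Cl
Why: Imidazole-promoted silylation protects the alcohol for the lithiation and ensures that the later furan oxidation gives the open enedione instead of an Achmatowicz pyranone.

Step 3
Reactants: 3 tert-butyldimethyl[(3-methylfuran-2-yl)methoxy]silane; 4 4-bromo-2-methylbut-1-ene
Product: 6 tert-butyldimethyl{[3-methyl-5-(3-methylbut-3-en-1-yl)furan-2-yl]methoxy}silane, via furyllithium 5 (not isolated)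
Conditions: n-BuLi, THF, −78 to 0 °C; then 4, −78 °C to rt
Reagents that add atoms: none
Why: α-Lithiation of the 2,3-disubstituted furan occurs at the only free α-position and the furyllithium is alkylated by the primary homoallylic bromide (SN2), which attaches C12–C15.

Step 4
Reactants: 6 tert-butyldimethyl{[3-methyl-5-(3-methylbut-3-en-1-yl)furan-2-yl]methoxy}silane
Product: 8 racemic 4-[5-({[tert-butyl(dimethyl)silyl]oxy}methyl)-4-methylfuran-2-yl]-2-methylbutan-1-ol, via B-alkyl-9-BBN adduct 7 (not isolated)
Conditions: 9-BBN, THF, 0 °C to rt; then NaOH, H2O2, 0 °C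
Reagents that add atoms: hydrogen peroxide, OO
Why: Anti-Markovnikov hydroboration–oxidation of the 1,1-disubstituted alkene gives the primary alcohol; the new methyl-bearing centre is left racemic on purpose because step 7 erases it through an enamine.

Step 5
Reactants: 8 racemic 4-[5-({[tert-butyl(dimethyl)silyl]oxy}methyl)-4-methylfuran-2-yl]-2-methylbutan-1-ol
Product: 9 racemic 4-[5-({[tert-butyl(dimethyl)silyl]oxy}methyl)-4-methylfuran-2-yl]-2-methylbutanal
Conditions: Dess–Martin periodinane, CH2Cl2, 0 °C to rt
Reagents that add atoms: none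
Why: Dess–Martin oxidation converts the primary alcohol into the aldehyde under conditions that the furan and the silyl ether tolerate.

Step 6
Reactants: 9 racemic 4-[5-({[tert-butyl(dimethyl)silyl]oxy}methyl)-4-methylfuran-2-yl]-2-methylbutanal
Product: 10 racemic (Z)-9-[(tert-butyldimethylsilyl)oxy]-2,7-dimethyl-5,8-dioxonon-6-enal
Conditions: NBS, NaHCO3, acetone/H2O (9:1), −20 °C
Reagents that add atoms: water, O
Why: Bromonium-induced hydrative ring opening of a 2,5-dialkylfuran unmasks the cis-2-ene-1,4-dione (C8 and C11 ketones across C9=C10), the furan oxygen becoming one of the two carbonyl oxygens.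

Step 7
Reactants: 10 racemic (Z)-9-[(tert-butyldimethylsilyl)oxy]-2,7-dimethyl-5,8-dioxonon-6-enal
Product: 12 (3aS,4R,5S,7R,7aS)-5-[(tert-butyldimethylsilyl)oxy]-4-hydroxy-3a,7-dimethylhexahydro-1H-indene-1,6(2H)-dione, via Michael adduct keto-aldehyde 11 (not isolated)
Conditions: 9-amino-9-deoxy-epi-quinine or 9-amino-9-deoxy-epi-quinidine (20 mol %; pseudo-enantiomer chosen for 14S), 2-fluorobenzoic acid (40 mol %), toluene (0.05 M), 25 °C
Reagents that add atoms: none
Why: The primary amine condenses with the aldehyde to an enamine (this erases the racemic C14–H centre, so both enantiomers of 10 converge) and C14 adds 5-exo-trig to C10 of the enedione, whose E/Z geometry is equilibrated by reversible amine addition and is therefore irrelevant; the catalyst-controlled face of the enamine fixes quaternary C14, the only centre of the core that cannot be corrected afterwards. Hydrolysis gives keto-aldehyde 11, in which C16 is the only enolisable carbon that can reach the now non-enolisable C15 aldehyde through an unstrained ring, so amine/acid-mediated enolisation of the siloxy ketone closes the cyclohexanone by a 6-(enolendo)-exo-trig aldol that forms C15–C16. The closest known reaction types are the amine-catalysed intramolecular Michael addition of formyl enones, primary-amine-catalysed Michael additions of α-branched aldehydes, and the Hajos–Parrish-type 6-enolendo aldol cyclisation as combined in organocatalytic Michael/aldol dominoes. Stereocontrol after C14 is thermodynamic: C10 (α to the C11 ketone) equilibrates to the cis ring fusion as 14β-15-keto steroids do, C9 and C16 are α to C8 and C15 is retro-aldol-labile, so the chair with the sp2 carbon C11 axial and C9–CH3, C15–OH and C16–OTBS all equatorial (15,16-trans, C15–OH syn to the C14 methyl) is expected to accumulate. The selectivity needed is 5-exo over 6-endo Michael addition (C10 is the unsubstituted alkene carbon) and aldehyde over ketone as the aldol acceptor (the alternative closures are four-membered or attack the less electrophilic ketones). A 1,2-silyl shift between O16 and O15 would be harmless because both oxygens carry the same group after step 8.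

Step 8
Reactants: 12 (3aS,4R,5S,7R,7aS)-5-[(tert-butyldimethylsilyl)oxy]-4-hydroxy-3a,7-dimethylhexahydro-1H-indene-1,6(2H)-dione
Product: 13 (3aS,4R,5S,7R,7aS)-4,5-bis[(tert-butyldimethylsilyl)oxy]-3a,7-dimethylhexahydro-1H-indene-1,6(2H)-dione
Conditions: TBSOTf, 2,6-lutidine, CH2Cl2, −78 to 0 °C
Reagents that add atoms: tert-butyldimethylsilyl trifluoromethanesulfonate, CC(C)(C)[Si](C)(C)OS(=O)(=O)C(F)(F)F
Why: Silyl triflate silylation of the hindered secondary alcohol removes the retro-aldol pathway for the later base steps and gives both carbinol oxygens the same protecting group.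

Step 9
Reactants: 13 (3aS,4R,5S,7R,7aS)-4,5-bis[(tert-butyldimethylsilyl)oxy]-3a,7-dimethylhexahydro-1H-indene-1,6(2H)-dione
Product: 15 C11 enol triflate of 13 (C11=C12; other centres unchanged), via potassium enolate 14 (not isolated)
Conditions: KN(SiMe3)2 (1.05 equiv), THF, −78 °C; then PhNTf2, −78 to 0 °C
Reagents that add atoms: N-phenyl-bis(trifluoromethanesulfonimide), O=S(=O)(N(c1ccccc1)S(=O)(=O)C(F)(F)F)C(F)(F)F
Why: Kinetic deprotonation by the hindered amide takes the only α-CH2 (C12 of the cyclopentanone) in preference to the α-methines at C9, C10 and C16, and O-sulfonylation of the enolate gives the C11=C12 enol triflate.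

Step 10
Reactants: 15 C11 enol triflate of 13; 16 tributyl(1-ethoxyvinyl)stannane
Product: 18 cyclopentenyl methyl ketone (acetyl on C11; C11=C12), via ethoxydiene 17 (not isolated)
Conditions: Pd(PPh3)4 (5 mol %), LiCl, THF, 65 °C; then 1 M HCl, rt
Reagents that add atoms: water, O
Why: Stille coupling of the alkenyl triflate with the 1-ethoxyvinyl stannane (an acetyl anion equivalent) followed by acid hydrolysis of the enol ether puts C1 and its future methylene carbon on C11 as an acetyl group.

Step 11
Reactants: 18 cyclopentenyl methyl ketone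
Product: 19 saturated methyl ketone (C11–H, C10–H and C14–CH3 on one face; acetyl cis to the C10–C9 bond)
Conditions: H2 (1 atm), Pd/C (10 wt %), EtOAc, rt
Reagents that add atoms: none
Why: Heterogeneous hydrogenation of the conjugated C11=C12 bond should deliver hydrogen to the convex face of the cis-hydrindane (the face of the angular methyl, away from the folded six-membered ring), which places C11–H syn to C10–H and the acetyl group on the concave face, cis to C9.

Step 12
Reactants: 19 saturated methyl ketone
Product: 21 bis(enol triflate) of 19 (C8=C9 plus C1=CH2), via dipotassium bis-enolate 20 (not isolated)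
Conditions: KN(SiMe3)2 (3 equiv), THF, −78 to −40 °C; then PhNTf2 (3 equiv), −78 to 0 °C
Reagents that add atoms: N-phenyl-bis(trifluoromethanesulfonimide), O=S(=O)(N(c1ccccc1)S(=O)(=O)C(F)(F)F)C(F)(F)F
Why: Kinetic double enolisation (the acetyl CH3, and C9–H of the C8 ketone in preference to C16–H, which is deactivated and shielded by the two silyloxy groups as is usual for α-silyloxy ketones) and O-sulfonylation gives both alkenyl triflates and removes the C9 stereocentre.

Step 13
Reactants: 22 3-methylglutaric anhydride
Product: 23 (S)-5-methoxy-3-methyl-5-oxopentanoic acid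
Conditions: MeOH (10 equiv), (DHQD)2AQN (10 mol %), Et2O, −40 °C
Reagents that add atoms: methanol, CO
Why: Cinchona-alkaloid-catalysed methanolysis differentiates the enantiotopic carbonyl groups of the prochiral anhydride (known desymmetrisation of 3-substituted glutaric anhydrides) and so sets the C5 methyl stereocentre.

Step 14
Reactants: 23 (S)-5-methoxy-3-methyl-5-oxopentanoic acid
Product: 24 methyl (S)-5-hydroxy-3-methylpentanoate
Conditions: BH3·SMe2, THF, 0 °C to rt
Reagents that add atoms: none
Why: Borane reduces the carboxylic acid chemoselectively in the presence of the methyl ester.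

Step 15
Reactants: 24 methyl (S)-5-hydroxy-3-methylpentanoate
Product: 25 methyl (S)-3-methyl-5-oxopentanoate
Conditions: Dess–Martin periodinane, CH2Cl2, 0 °C
Reagents that add atoms: none
Why: Dess–Martin oxidation gives the aldehyde, which is used at once because the hydroxy ester precursor lactonises on standing.

Step 16
Reactants: 25 methyl (S)-3-methyl-5-oxopentanoate; 26 2-(dichloromethyl)-4,4,5,5-tetramethyl-1,3,2-dioxaborolane
Product: 27 methyl (S,E)-3-methyl-6-(4,4,5,5-tetramethyl-1,3,2-dioxaborolan-2-yl)hex-5-enoate
Conditions: CrCl2, LiI, THF, rt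
Reagents that add atoms: none
Why: Takai–Utimoto boryl olefination (a geminal dichromium species from the dihalomethylboronate adds to the aldehyde and eliminates) gives the E-alkenylboronate and fixes the C2=C3 geometry.

Step 17
Reactants: 21 bis(enol triflate); 27 methyl (S,E)-3-methyl-6-(4,4,5,5-tetramethyl-1,3,2-dioxaborolan-2-yl)hex-5-enoate
Product: 28 diene ester (C1–C2 coupled; C8 enol triflate intact)
Conditions: Pd(PPh3)4 (5 mol %), K3PO4, THF/H2O, rt
Reagents that add atoms: none
Why: Suzuki–Miyaura coupling should occur only at the unhindered 1,1-disubstituted C1 triflate, because oxidative addition to the tetrasubstituted C8 triflate flanked by C9–CH3 and C16–OTBS is much slower; the C1–C2 bond forms with retention of the E geometry and completes the 2-substituted 1,3-diene.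

Step 18
Reactants: 28 diene ester
Product: 29 diene aldehyde (C7 aldehyde; C8 enol triflate)
Conditions: (i-Bu)2AlH, CH2Cl2, −78 °C
Reagents that add atoms: none
Why: At −78 °C the aluminium hemiacetal formed from the methyl ester is stable and collapses to the C7 aldehyde only on work-up.

Step 19
Reactants: 29 diene aldehyde
Product: 30 macrocyclic (7S)-alcohol (target skeleton with C15 and C16 as TBS ethers)
Conditions: CrCl2 (10 equiv), NiCl2 (0.1 equiv), DMF, 0.002 M, rt
Reagents that add atoms: none
Why: Nozaki–Hiyama–Kishi reaction: zerovalent nickel inserts into the C8–OTf bond, transmetalation gives the alkenylchromium and this adds to the C7 aldehyde under high dilution to close the 11-membered ring; the chromium-bound oxygen should sit on the outside of the forming ring with the aldehyde hydrogen inside, which corresponds to the (S) carbinol.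

Step 20
Reactants: 30 macrocyclic (7S)-alcohol
Product: 31 C7 acetate bis-TBS ether
Conditions: Ac2O, DMAP, pyridine, CH2Cl2, 0 °C
Reagents that add atoms: acetic anhydride, CC(=O)OC(C)=O
Why: DMAP-catalysed acylation of the only free (allylic, secondary) hydroxyl gives the C7 acetate.

Step 21
Reactants: 31 C7 acetate bis-TBS ether
Product: 32 CNP0291538.1
Conditions: HF·pyridine, pyridine, THF, 0 °C to rt
Reagents that add atoms: none
Why: Fluoride cleaves both silyl ethers (buffered HF·pyridine should leave the allylic acetate and the diene untouched) and releases the trans-diol of the target.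

**Compound list**

1 | methyl 3-methylfuran-2-carboxylate | COC(=O)c1occc1C | starting material
2 | (3-methylfuran-2-yl)methanol | OCc1occc1C | intermediate
3 | tert-butyldimethyl[(3-methylfuran-2-yl)methoxy]silane | CC(C)(C)[Si](C)(C)OCc1occc1C | intermediate
4 | 4-bromo-2-methylbut-1-ene | C=C(C)CCBr | starting material
5 | 5-lithio derivative of 3 (furyllithium, not isolated) | [Li]c1cc(C)c(CO[Si](C)(C)C(C)(C)C)o1 | intermediate
6 | tert-butyldimethyl{[3-methyl-5-(3-methylbut-3-en-1-yl)furan-2-yl]methoxy}silane | CC(C)(C)[Si](C)(C)OCc1oc(CCC(C)=C)cc1C | intermediate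
7 | B-alkyl-9-borabicyclo[3.3.1]nonane adduct of 6 (not isolated) | CC(CCc1cc(C)c(CO[Si](C)(C)C(C)(C)C)o1)CB1C2CCCC1CCC2 | intermediate
8 | racemic 4-[5-({[tert-butyl(dimethyl)silyl]oxy}methyl)-4-methylfuran-2-yl]-2-methylbutan-1-ol | CC(C)(C)[Si](C)(C)OCc1oc(CCC(C)CO)cc1C | intermediate
9 | racemic 4-[5-({[tert-butyl(dimethyl)silyl]oxy}methyl)-4-methylfuran-2-yl]-2-methylbutanal | CC(C)(C)[Si](C)(C)OCc1oc(CCC(C)C=O)cc1C | intermediate
10 | racemic (Z)-9-[(tert-butyldimethylsilyl)oxy]-2,7-dimethyl-5,8-dioxonon-6-enal | CC(C)(C)[Si](C)(C)OCC(=O)/C(C)=C\C(=O)CCC(C)C=O | intermediate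
11 | (1S,2S)-2-{4-[(tert-butyldimethylsilyl)oxy]-3-oxobutan-2-yl}-1-methyl-3-oxocyclopentane-1-carbaldehyde, both epimers at the side-chain CH–CH3 (Michael adduct, not isolated) | CC(C)(C)[Si](C)(C)OCC(=O)C(C)[C@@H]1C(=O)CC[C@]1(C)C=O | intermediate
12 | (3aS,4R,5S,7R,7aS)-5-[(tert-butyldimethylsilyl)oxy]-4-hydroxy-3a,7-dimethylhexahydro-1H-indene-1,6(2H)-dione (cis-fused; C15–OH syn to the angular methyl, C16–OTBS trans to it) | O=C1[C@H](C)[C@@H]2C(=O)CC[C@]2(C)[C@@H](O)[C@@H]1O[Si](C)(C)C(C)(C)C | intermediate
13 | (3aS,4R,5S,7R,7aS)-4,5-bis[(tert-butyldimethylsilyl)oxy]-3a,7-dimethylhexahydro-1H-indene-1,6(2H)-dione | O=C1[C@H](C)[C@@H]2C(=O)CC[C@]2(C)[C@@H](O[Si](C)(C)C(C)(C)C)[C@@H]1O[Si](C)(C)C(C)(C)C | intermediate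
14 | potassium C11/C12 enolate of 13 (not isolated) | O=C1[C@H](C)[C@@H]2C([O-])=CC[C@]2(C)[C@@H](O[Si](C)(C)C(C)(C)C)[C@@H]1O[Si](C)(C)C(C)(C)C.[K+] | intermediate
15 | C11 enol triflate of 13 (C11=C12; cis ring fusion; C9, C14, C15, C16 as in 13) | O=C1[C@H](C)[C@@H]2C(OS(=O)(=O)C(F)(F)F)=CC[C@]2(C)[C@@H](O[Si](C)(C)C(C)(C)C)[C@@H]1O[Si](C)(C)C(C)(C)C | intermediate
16 | tributyl(1-ethoxyvinyl)stannane | CCCC[Sn](CCCC)(CCCC)C(=C)OCC | starting material
17 | 1-ethoxyvinyl diene from 15 (not isolated) | O=C1[C@H](C)[C@@H]2C(C(=C)OCC)=CC[C@]2(C)[C@@H](O[Si](C)(C)C(C)(C)C)[C@@H]1O[Si](C)(C)C(C)(C)C | intermediate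
18 | cyclopentenyl methyl ketone: acetyl on C11, C11=C12, C8 ketone, C15 and C16 TBS ethers | O=C1[C@H](C)[C@@H]2C(C(C)=O)=CC[C@]2(C)[C@@H](O[Si](C)(C)C(C)(C)C)[C@@H]1O[Si](C)(C)C(C)(C)C | intermediate
19 | saturated methyl ketone: acetyl on C11 cis to the C10–C9 bond (C11–H, C10–H and C14–CH3 on one face) | O=C1[C@H](C)[C@@H]2[C@H](C(C)=O)CC[C@]2(C)[C@@H](O[Si](C)(C)C(C)(C)C)[C@@H]1O[Si](C)(C)C(C)(C)C | intermediate
20 | dipotassium bis-enolate of 19 (C8=C9 and C1=CH2; not isolated) | [K+].[K+].[O-]C1=C(C)[C@@H]2[C@H](C(=C)[O-])CC[C@]2(C)[C@@H](O[Si](C)(C)C(C)(C)C)[C@@H]1O[Si](C)(C)C(C)(C)C | intermediate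
21 | bis(enol triflate): C8(OTf)=C9(CH3) in the six-membered ring and C1(OTf)=CH2 on C11 | FC(F)(F)S(=O)(=O)OC1=C(C)[C@@H]2[C@H](C(=C)OS(=O)(=O)C(F)(F)F)CC[C@]2(C)[C@@H](O[Si](C)(C)C(C)(C)C)[C@@H]1O[Si](C)(C)C(C)(C)C | intermediate
22 | 3-methylglutaric anhydride | CC1CC(=O)OC(=O)C1 | starting material
23 | (S)-5-methoxy-3-methyl-5-oxopentanoic acid | OC(=O)C[C@H](C)CC(=O)OC | intermediate
24 | methyl (S)-5-hydroxy-3-methylpentanoate | OCC[C@H](C)CC(=O)OC | intermediate
25 | methyl (S)-3-methyl-5-oxopentanoate | O=CC[C@H](C)CC(=O)OC | intermediate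
26 | 2-(dichloromethyl)-4,4,5,5-tetramethyl-1,3,2-dioxaborolane | ClC(Cl)B1OC(C)(C)C(C)(C)O1 | starting material
27 | methyl (S,E)-3-methyl-6-(4,4,5,5-tetramethyl-1,3,2-dioxaborolan-2-yl)hex-5-enoate | CC1(C)OB(/C=C/C[C@H](C)CC(=O)OC)OC1(C)C | intermediate
28 | diene ester: C11 carries the 2-substituted (E)-1,3-diene chain ending in the methyl ester (C7); C8 enol triflate retained | FC(F)(F)S(=O)(=O)OC1=C(C)[C@@H]2[C@H](C(=C)/C=C/C[C@H](C)CC(=O)OC)CC[C@]2(C)[C@@H](O[Si](C)(C)C(C)(C)C)[C@@H]1O[Si](C)(C)C(C)(C)C | intermediate
29 | diene aldehyde: as 28 with the ester reduced to the C7 aldehyde | FC(F)(F)S(=O)(=O)OC1=C(C)[C@@H]2[C@H](C(=C)/C=C/C[C@H](C)CC=O)CC[C@]2(C)[C@@H](O[Si](C)(C)C(C)(C)C)[C@@H]1O[Si](C)(C)C(C)(C)C | intermediate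
30 | macrocyclic (7S)-alcohol: target skeleton with free C7–OH and C15, C16 as TBS ethers | C=C1/C=C/C[C@H](C)C[C@H](O)C2=C(C)[C@@H]3[C@H]1CC[C@]3(C)[C@@H](O[Si](C)(C)C(C)(C)C)[C@@H]2O[Si](C)(C)C(C)(C)C | intermediate
31 | C7 acetate of 30 | C=C1/C=C/C[C@H](C)C[C@H](OC(C)=O)C2=C(C)[C@@H]3[C@H]1CC[C@]3(C)[C@@H](O[Si](C)(C)C(C)(C)C)[C@@H]2O[Si](C)(C)C(C)(C)C | intermediate
32 | CNP0291538.1 | C=C1/C=C/C[C@H](C)C[C@H](OC(C)=O)C2=C(C)[C@@H]3[C@H]1CC[C@]3(C)[C@@H](O)[C@@H]2O | target

**Totals**

Total steps: 21. Longest linear sequence: 17 (steps 1–12, then 17–21); the boronate 27 is made in 4 steps (13–16).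

**Three steps most likely to fail**

Step 7. What may go wrong: the enamine adds with too little facial discrimination, the primary amine is consumed by Paal–Knorr condensation with the 1,4-dicarbonyl array, or the aldol settles in the other chair, with both carbinol centres inverted (the two all-equatorial chairs are estimated to be close in energy, so the C15/C16 outcome is the least certain element of the route). The fallback sets out from 10 and comes back at 12. It separates the two bond formations and sets C14 with a stoichiometric chiral secondary amine, which cannot form a pyrrole. Condensation of 10 with 2-(methoxymethyl)pyrrolidine (the enantiomer that delivers (S)-configured C14; 4 Å sieves, toluene) should give the enamine of 10 F1, which cyclises at 0–25 °C and, after addition of AcOH, is present as the iminium acetate of the Michael adduct F2. Buffered hydrolysis (NaOAc, THF/H2O) releases keto-aldehyde 11, now isolated and purified. Catalytic DBU in CH2Cl2 then closes C15–C16 under purely thermodynamic control to 12, and a minor aldol diastereomer can be recycled by resubmission to DBU.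

Step 19. What may go wrong: the alkenylchromium adds to both faces of the C7 aldehyde, so that the ring closes to a mixture of C7 epimers. The fallback sets out from 30 as obtained (epimeric at C7) and comes back at 30. It moves the stereocontrol from the C–C bond formation to a reagent-controlled reduction. Dess–Martin oxidation of the epimer mixture should give the macrocyclic C7 enone F7, and reduction with (R)-2-methyl-CBS-oxazaborolidine and BH3·SMe2 (the (S)-catalyst if the other sense is required) should return the (7S)-alcohol 30.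

Step 12. What may go wrong: deprotonation at C16 competes with deprotonation at C9, giving the regioisomeric C8=C16 enol triflate or β-elimination of the C15 silyloxy group. The fallback sets out from 19 and comes back at 21. It blocks C16 with a temporary ring instead of relying on kinetic discrimination. HF·pyridine converts 19 into the keto-diol F3, and 2,2-dimethoxypropane with PPTS gives the trans-fused acetonide F4, in which a C16 enolate would place an sp2 carbon at a trans ring fusion of the dioxolane. KN(SiMe3)2 and PhNTf2 then give the acetonide bis(enol triflate) F5, aqueous AcOH removes the strained acetonide to the diol bis(enol triflate) F6, and TBSOTf with 2,6-lutidine returns to 21.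

**Further compounds**

F1 | step 7 | enamine of 10 with 2-(methoxymethyl)pyrrolidine (the structures of F1 and F2 do not show the hand of this amine) | CC(C)(C)[Si](C)(C)OCC(=O)/C(C)=C\C(=O)CCC(C)=CN1CCCC1COC
F2 | step 7 | iminium acetate of the Michael adduct | CC(C)(C)[Si](C)(C)OCC(=O)C(C)[C@@H]1C(=O)CC[C@]1(C)C=[N+]1CCCC1COC.CC(=O)[O-]
F3 | step 12 | keto-diol (19 without its two silyl groups) | O=C1[C@H](C)[C@@H]2[C@H](C(C)=O)CC[C@]2(C)[C@@H](O)[C@@H]1O
F4 | step 12 | trans-fused acetonide of F3 | O=C1[C@H](C)[C@@H]2[C@H](C(C)=O)CC[C@]2(C)[C@@H]3[C@@H]1OC(C)(C)O3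
F5 | step 12 | acetonide bis(enol triflate) | O=S(=O)(OC1=C(C)[C@@H]2[C@H](C(=C)OS(=O)(=O)C(F)(F)F)CC[C@]2(C)[C@@H]3[C@@H]1OC(C)(C)O3)C(F)(F)F
F6 | step 12 | diol bis(enol triflate) | O=S(=O)(OC1=C(C)[C@@H]2[C@H](C(=C)OS(=O)(=O)C(F)(F)F)CC[C@]2(C)[C@@H](O)[C@@H]1O)C(F)(F)F
F7 | step 19 | macrocyclic C7 enone bis-TBS ether | C=C1/C=C/C[C@H](C)CC(=O)C2=C(C)[C@@H]3[C@H]1CC[C@]3(C)[C@@H](O[Si](C)(C)C(C)(C)C)[C@@H]2O[Si](C)(C)C(C)(C)C
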